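The time of a reading is the first thing I throw away. If both exchanges are first order in incoming ligand, dividing the rate of second exchange by the rate of first exchange cancels the clock and the ligand. Let a be the starting complex and b the complex with one exchanged, as fractions of the charge, and let c be what is missing from a plus b, which I take as complex with two exchanged. Then c rises by s·b/a per unit fall of a, where s is the ratio of the rate constants.

| flask | starting complex | incoming ligand | scavenger | remark | time |
|---|---|---|---|---|---|
| delta | 0.10 M | 0.067 M | 0.10 M | run made earlier |  |
| theta | 0.10 M | 0.15 M | 0.10 M | run made earlier |  |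
| gamma | 0.15 M | 0.10 M | 0.10 M | run made earlier |  |
| flask | 0.10 M | 0.100 M | 0.100 M |  | 50 min |

| run | time / min | complex with one exchanged / % | starting complex / % |
|---|---|---|---|
| delta | 2.00 | 3.2 | 97.2 |
| delta | 6.00 | 7.9 | 92.0 |
| delta | 12.0 | 16.0 | 83.8 |
| delta | 15.0 | 17.5 | 81.8 |
| delta | 25.0 | 24.9 | 72.3 |
| delta | 30.0 | 26.7 | 70.1 |
| delta | 40.0 | 30.2 | 66.2 |
| theta | 6.00 | 17.9 | 81.7 |
| theta | 12.0 | 28.9 | 68.2 |
| theta | 15.0 | 32.0 | 62.6 |
| theta | 25.0 | 41.0 | 49.3 |
| theta | 30.0 | 44.1 | 43.7 |
| theta | 40.0 | 46.9 | 36.7 |
| gamma | 4.00 | 8.4 | 91.7 |
| gamma | 10.0 | 17.5 | 80.8 |
| gamma | 20.0 | 27.7 | 70.4 |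
| gamma | 30.0 | 33.2 | 62.5 |
| gamma | 40.0 | 35.6 | 58.0 |

(standard deviation of a reading: 0.5 percentage points)

- amounts and yields of leaving ligand count idle adduct too
- what was read earlier has a scatter of 0.5 percentage points, one standard deviation
- steps that have been proposed: scavenger + leaving ligand -> scavenged by-product; leaving ligand + starting complex <-> idle adduct; leaving ligand + complex with one exchanged -> side product; starting complex + incoming ligand -> leaving ligand + complex with one exchanged; complex with one exchanged + incoming ligand -> leaving ligand + complex with two exchanged

* equivalents of incoming ligand to starting complex, everything else as given, that leave most complex with one exchanged at 50 min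
* the amount of complex with one exchanged then, in percent of the starting complex charged
* the amount of complex with one exchanged with the amounts as given

Two runs give s separately. In the theta run, the chord from 25.0 min to 40.0 min gives 0.504. In the gamma run, which has other charges, I sum b/a over the fall of a from the start to 40.0 min and set the sum against c, which gives 0.530. That c is 6.40%, read with a scatter of 0.5 percentage points per reading, and the two values of s lie within what that scatter allows, so I take them as one. Their mean, 0.517, is my s, the second rate constant over the first, the selectivity factor.

Integrated, s gives b = (a^s − a)/(1 − s), and b peaks where s·b/a reaches one, at a = 25.5% and b = 49.3%. The first theta reading gives a value for the first rate constant, k = 0.00399 M⁻¹ s⁻¹. For the flask, simple second-order decay puts a at 45.5%, and the curve then gives b = 43.6%. This decay leaves out the ligand drawn by second exchange, so I hold both as first estimates. For reaching the peak in 50 min, with ligand falling evenly, I reckon about 1.64 equivalents.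

The forecast gives 42.5% for the flask as charged, and 47.5% at 1.65 equiv, and its ground reads: “The rates fit simple second-order exchange.”

The flask as charged gives 42.4%, and the best charge gives 48.3% at 1.64 equiv. At 50.0 min the flask as charged makes complex with one exchanged 2.06 times faster than it uses it up, each step taken net. From the flask's a and b at that time, a/(s·b) comes to 2.15.

    scavenger + leaving ligand → scavenged by-product (k = 2.68 M⁻¹ s⁻¹)
    leaving ligand + starting complex ⇌ idle adduct, settled at all times (K = 2.62 M⁻¹)
    leaving ligand + complex with one exchanged → side product (k = 0.0161 M⁻¹ s⁻¹)
    starting complex + incoming ligand → leaving ligand + complex with one exchanged (k = 0.00409 M⁻¹ s⁻¹)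
    complex with one exchanged + incoming ligand → leaving ligand + complex with two exchanged (k = 0.00216 M⁻¹ s⁻¹)

For a neighbour flask charged with 0.040 M of starting complex, I take the mean ligand as the ligand charge less 0.0200 M, so a = 38.4% and s puts b at 46.7%. Computed, that neighbour flask holds 36.7% of starting complex and 47.0% of complex with one exchanged.

The numbers in the tables were generated by integration from invented constants; noise was put on by code.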